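Start from slowness: substrate becomes intermediate on free catalyst, then intermediate and reagent become product on second catalyst, and in spring the second of these steps is the one that sets the pace, since its half-life as charged is 24 s against 0.51 s for the first.

| setting | spring | dawn | summer | midnight |
|---|---|---|---|---|
| substrate | 2.0 mM | 2.0 mM | 2.0 mM (fed, over 12.0 s) | 2.0 mM |
| reagent | 2.40 mM | 2.40 mM | 2.40 mM | 2.40 mM (fed, over 12.0 s) |
| free catalyst | 2.0 µM | 2.0 µM | 2.0 µM | 2.0 µM |
| second catalyst | 100 µM | 100 µM | 100 µM | 100 µM |
| time | 15 s |  | 15 s | 15 s |
| remark | a closed flask charged with all of it at once and left for 15 s | a single well-mixed tank run continuously and read at steady state, 15 s in it on average | all but substrate at the start; substrate goes in evenly over 12.0 s, the run ends at 15 s | all but reagent at the start; reagent goes in evenly over 12.0 s, the run ends at 15 s |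

    substrate + free catalyst → free catalyst + intermediate (k1 = 6.8 × 10⁵ M⁻¹ s⁻¹)
    reagent + second catalyst + intermediate → second catalyst + product (k2 = 1.2 × 10⁵ M⁻² s⁻¹)
    free catalyst ⇌ dormant form (K3 = 0.48, k3 = 0.96 s⁻¹)

- the stated concentrations are those of everything mixed, before any reaction; amounts are the same in each set-up
- the feed brings no volume worth counting
- run time (spring): 15 s

- the set-up with the highest amount of product at the outlet or at the end, in percent of the substrate put in ("none" if the first two lie within 2 percentage points) (spring / dawn / summer / midnight / none)
- amount of product at the outlet or at the end, in percent of the substrate put in, spring
- amount of product at the outlet or at the end, in percent of the substrate put in, dawn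
- amount of product at the outlet or at the end, in percent of the substrate put in, summer
- amount of product at the outlet or at the end, in percent of the substrate put in, midnight

Ask first what the end state must be. Substrate is the limiting reagent, so the state each flask in a closed vessel moves towards holds the substrate charge as product, with 0.400 mM of reagent over. Then ask how fast it is approached. My clock is the finishing rate f, the second step's constant times reagent and second catalyst as charged, 0.0288 s⁻¹: a pseudo-first-order rate constant for intermediate. The first step adds a lag L. With 67.6% of the catalyst free at equilibrium with the dormant form, L is 1.09 s.

Now take two extreme versions of spring. If reagent stayed at its charge for the 13.9 s after the lag, the yield would be one minus the exponential of minus f times that time, 33.0%. If reagent stood from the start where that yield leaves it, 1.74 mM, the same sum would give 25.2%. The real reagent falls gradually from the first level towards the second, so spring lies between them, and I commit to the midpoint, 29.1%.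

The other flasks get the first extreme too. In summer, and in midnight, the dosed charge arrives on average 6.00 s late, which shortens the time; midnight has its substrate from the start, and L is shorter than that wait, so I take no lag there. The dawn tank uses the steady-state form fτ/(1+fτ), with τ its mean 15 s, times the first step's conversion.

| Set-up | Mine, reagent held at charge | Forecast |
|---|---|---|
| spring | 33.0% | 29.5% |
| dawn | 28.1% | 24% |
| summer | 20.4% | 18.5% |
| midnight | 22.8% | 20.5% |

The forecast names spring: “The batch therefore wins, the tank loses by running at outlet concentrations”.

The simulation gives spring as best, with 29.4% there, 24.0% in dawn, 18.5% in summer and 20.5% in midnight.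

Take a neighbour flask, like summer but with 9.6 mM of reagent, which is 4.80 equiv to substrate. Its finishing rate is f scaled by the reagent charge, 0.115 s⁻¹, and its time after the dosing wait and the lag is still 7.91 s. Reagent held at charge gives 59.8%. Reagent standing at the level that yield leaves, 8.40 mM, gives 55.0%. The simulated neighbour ends with 53.9% as product, 1 percentage point under that lower figure, and with 45.5% as intermediate.

The numbers were chosen freely; the result is computed.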